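## The problem

Phenylcandilide B (19) is methyl 2-[6-(4-hydroxyphenyl)-4,7-dimethoxy-3-methyl-1-benzofuran-2-yl]acetate: a furan (ring A) fused to a benzene (ring B), with a 4-hydroxyphenyl group (ring C) joined to C6 by a biaryl bond. There are no stereocentres, so the whole difficulty is regiochemical. Ring B carries five different substituents in a fixed order (C3a carbon, C4 OMe, C5 H, C6 aryl, C7 OMe, C7a oxygen), and ring A carries two different carbon substituents at C2 and C3. Three oxygens sit on ring B, two as methyl ethers and one as the furan oxygen; a route from a polyphenol would have to tell them apart, whereas a route that builds ring B from fragments can place each one in its final form. The fragile parts are the methyl ester on a doubly activated methylene (enolisable, easily hydrolysed or condensed), the free phenol of ring C, and the electron-rich hydroquinone-ether ring B, which is open to oxidation and to electrophilic attack at C5. This argues for bringing in the ester side chain late under non-hydrolytic conditions and for masking the phenol as a benzyl ether. The enabling feature is that the run C3a–C7a–C7–C6, with its acyl-type carbon (C3 and its methyl), oxygen, methoxy and aryl substituents, is exactly the C3–C4–C5–C6 pattern of a 3-acetyl-4-oxy-5-methoxy-6-aryl-2-pyrone, a cyclised polyketide-type chain. The remaining pair C4(OMe)–C5(H) corresponds to a ketene acetal less one alcohol, so ring B can be formed by an inverse-demand Diels–Alder reaction with every substituent already in place.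

## Retrosynthesis

**Benzyl ether.** The last cut is the O–CH2Ph bond on ring C, so 19 comes from its benzyl ether 18. A benzyl group survives the enolate, hydride, acid and hot ketene acetal conditions used earlier, which a silyl or acyl mask would not. Its hydrogenolysis touches neither the methyl ester nor the fully substituted furan double bond. The skeleton is not simplified, but the free phenol is kept out of every basic and acylating step.

**Ring A.** In 18 the C2=C3 double bond and the O1–C2 bond are cut together, giving the phosphonium salt 14 and the acid chloride 15. The neighbouring cut (O1–C2 plus C2–C3, with C2 as an enolate carbon) would give a benzofuran-2-carboxylate one carbon short. Attaching the side chain to a finished C2-unsubstituted benzofuran is not dependable. Only the olefination cut brings in the whole CH2CO2Me unit in one operation. Precursor 14 lacks both ring A and the ester. The forward reaction must acylate the phenol oxygen (16), form the ylide (17), and close a five-membered ring onto an aryl ester carbonyl before the malonate methylene interferes.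

**Functional group changes.** The C–P bond of 14 is traced to the benzylic alcohol 13, the alcohol to ketone 12, and the free phenol of 12 to the methoxymethyl ether 11. No skeletal bond is removed, but an o-oxygenated acetophenone is revealed whose acetyl carbon is C3 and whose methyl is the C3 methyl. The forward steps need only chemoselectivity: acetal cleavage that leaves the benzyl ether, a hydride reduction, and substitution at a benzylic carbon that ionises readily because of the ortho hydroxyl.

**Ring B (key cut).** In 11 the bonds C3a–C4 and C5–C6 (benzofuran numbering) are cut, giving pyrone 7 and ketene acetal 8. A biaryl coupling followed by stepwise substitution of a trioxygenated benzene would fight the directing effects of three oxygens. Other (4+2) partitions of ring B would need an alkoxyalkyne or would put the acetyl group on the two-carbon partner. This cut is the only one in which the four-carbon component has an acceptor at a diene terminus and the two-carbon partner is a stable commercial donor. A benzene with five different substituents becomes a heterocycle whose substituents are fixed by its own ring synthesis. The forward reaction must give a regioselective inverse-demand cycloaddition, decarboxylation of bridged adduct 9 and loss of one methoxy group from 10, and the acetal at O4 must survive the heat.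

**Pyrone substituents.** Pyrone 7 is simplified by removing the methoxymethyl group (to 6) and then the C3–acetyl bond (to 4). C3 is the only unsubstituted ring carbon of 4 and its nucleophilic site, so C-acetylation through enol acetate 5 needs no regiocontrol. The acidic chelated enol of 6 is capped so that it can neither protonate 8 nor be methylated by it. Compound 4 is a plain 4-hydroxy-2-pyrone.

**Open chain.** The lactone C–O bond of 4 is opened to the triketo ester 3, and the C4–C5 bond of 3 is cut to β-keto ester 1 and benzoate 2. This polyketide-type assembly is preferred to cross-coupling on a halopyrone because it sets the biaryl bond, the C5 methoxy group and the C4 oxygen from two commercial esters in two steps. The forward reaction needs γ-selective acylation of the dianion of 1 and cyclisation through the enol oxygen of the aryl ketone.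

## Roads not taken

**Alternative 1:** The cut runs through C4–C5, C6–C7 and C7–C7a, so ring B would be built on a preformed furan by a Dötz benzannulation.
- Forward step: the chromium carbene complex A2 (made from Cr(CO)6) is heated with the terminal alkyne A3. Alkyne and one carbonyl ligand insert, and the dienylketene closes on the free furan α-carbon to give benzofuranol A1.
- Merits: the usual regiochemistry for terminal alkynes places the aryl group next to the new hydroxyl, as required. The carbene methoxy group becomes the C4 ether and the C7 oxygen emerges free, so the two oxygens are distinguished at no cost. A1 is probably reached in fewer steps than 11, and this must be conceded.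
- Weak points: A1 has nothing at C2. The CH2CO2Me group would have to go onto a finished electron-rich benzofuran, either by C2-lithiation and alkylation with a haloacetate (a poor electrophile for aryllithiums) or by carbenoid insertion (which tends to cyclopropanate C2=C3). Neither can be defended as well precedented. The furyl-metal precursor of A2 needs a 3,4-disubstituted furan, which is awkward to reach, and the reaction is stoichiometric in chromium. A1 is an oxidation-prone hydroquinone monoether that must be methylated at once.
- Comparison: against the shorter core synthesis, the chosen plan offers a side chain installed by a defined acylation–olefination (14 + 15 → 18), metal-free ring construction, and catalogue starting materials throughout.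

**Alternative 2:** The cut is O1–C2 together with the bond from the side-chain CH2 to the ester carbon.
- Forward step: phenol A5 is cyclised with catalytic PdCl2 (divalent palladium) and CuCl2 as reoxidant under carbonylative conditions in an alcohol solvent. A 5-exo alkoxypalladation, carbonyl insertion and alcoholysis give the trans-dihydrobenzofuran A4, which must then be dehydrogenated to 18.
- Merits: the step is catalytic, builds the ester side chain from one-carbon feedstock as the ring forms, and belongs to a well-established class for 2-allylphenols. The branched allyl group of A5 could come from an aromatic Claisen rearrangement. This closure of ring A is at least as well precedented as steps 7–9 of the chosen plan and is shorter counted from the phenol.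
- Weak points: it says nothing about ring B. A5 is itself a pentasubstituted benzene with three distinct oxygens and a biaryl bond, so the real problem is only moved. Two stereocentres are made and then destroyed. Dehydrogenation of A4 needs a quinone-type oxidant beside a hydroquinone-ether ring and an enolisable ester, with a risk of over-oxidation. β-Hydride loss from the primary alkylpalladium (a Wacker-type outcome) competes with carbonylation, and CuCl2 can chlorinate C5.
- Comparison: the chosen plan gives up the more elegant ring-A step in exchange for an actual solution of ring B, and reaches the furan directly at the aromatic oxidation level.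

**Alternative 3:** The cut is C6–C7 and C4–C5, with ring B made by a Hauser–Kraus annulation onto a furan.
- Forward step: the anion of sulfonyl lactone A7 adds to the β-carbon of cinnamate A8, the ester enolate closes on the lactone carbonyl and sulfinate is expelled, giving hydroquinone A6.
- Merits: the furan with its complete side chain is present from the start, so no late ring-A construction is needed. Both oxygens at C4 and C7 appear together and can be methylated in one operation, which fits the two methoxy groups of the target. The aryl group is placed unambiguously. In these respects it is better than the chosen plan, which spends four steps on ring A after the key step.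
- Weak points: A6 has a carboxyl group at C5 that the target lacks. Removing it (tert-butyl ester cleavage, then protodecarboxylation of a hindered electron-rich benzoic acid beside a methyl ester) adds two uncertain steps. β-Aryl acrylates are sluggish acceptors in this annulation. A7 has a second acidic site, the CH2 between furan and ester, which competes under the strong base. A7 is a tetrasubstituted furan whose preparation is likely longer than that of 7, and A6 is air-sensitive.
- Comparison: the chosen plan reaches its key precursor 7 in four steps from commercial open-chain esters, with every oxygen already in its final form and no ring substituent to remove afterwards.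

Key step: step 5

Assumption: 3 and 6 are drawn as single tautomers (triketo ester and 3-acetyl-4-hydroxypyrone) although both will exist largely as chelated enols; all chiral compounds of the route are racemic.

## Route

Step 1
Reactants: 1 methyl 4-methoxyacetoacetate (methyl 4-methoxy-3-oxobutanoate); 2 methyl 4-(benzyloxy)benzoate
Product: 3 methyl 5-[4-(benzyloxy)phenyl]-4-methoxy-3,5-dioxopentanoate
Conditions: 1 (2 equiv), LiN(iPr)2 (LDA, 4 equiv), THF, −78 to 0 °C; then 2, −78 °C to rt; aq. HCl
Reagents that add atoms: none
Why: Claisen-type γ-acylation of the acetoacetate dianion: the second deprotonation makes the methoxy-bearing C4 the most nucleophilic carbon and it attacks the non-enolisable benzoate; a second equivalent of dianion serves as base because the triketo ester is more acidic than 1. The new stereocentre at C4 lies between two carbonyls and is lost on enolisation, so none has to be controlled.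

Step 2
Reactants: 3 methyl 5-[4-(benzyloxy)phenyl]-4-methoxy-3,5-dioxopentanoate
Product: 4 6-[4-(benzyloxy)phenyl]-4-hydroxy-5-methoxy-2H-pyran-2-one
Conditions: DBU, toluene, reflux; then dilute HCl
Reagents that add atoms: none
Why: Base-mediated lactonisation of a 3,5-dioxo ester: the enol oxygen of the aryl ketone attacks the ester carbonyl (6-exo-trig), methanol is expelled and the ring settles as the 4-hydroxy-2-pyrone; this is a standard route to 6-aryl-4-hydroxy-2-pyrones.

Step 3
Reactants: 4 6-[4-(benzyloxy)phenyl]-4-hydroxy-5-methoxy-2H-pyran-2-one
Product: 6 3-acetyl-6-[4-(benzyloxy)phenyl]-4-hydroxy-5-methoxy-2H-pyran-2-one, via 4-acetoxypyrone 5 (not isolated)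
Conditions: AcOH, DCC, DMAP, toluene, rt to 80 °C
Reagents that add atoms: acetic acid, CC(=O)O
Why: Steglich-type O-acylation gives enol acetate 5, and DMAP then moves the acetyl group from oxygen to C3 (Fries-type 1,3-acyl shift through an acylpyridinium–pyronate ion pair), the usual way to 3-acyl-4-hydroxy-2-pyrones. C3 is the only free and the most nucleophilic ring carbon, and the chelated tricarbonyl product is the thermodynamic sink.

Step 4
Reactants: 6 3-acetyl-6-[4-(benzyloxy)phenyl]-4-hydroxy-5-methoxy-2H-pyran-2-one
Product: 7 3-acetyl-6-[4-(benzyloxy)phenyl]-5-methoxy-4-(methoxymethoxy)-2H-pyran-2-one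
Conditions: MOMCl, iPr2NEt, CH2Cl2, 0 °C to rt
Reagents that add atoms: chloromethyl methyl ether, COCCl
Why: O-alkylation of the acidic chelated enol by a hard oxocarbenium-type electrophile; the ring 4-oxygen carries most of the charge of the tricarbonyl anion and hard alkylating agents cap 3-acyl-4-hydroxy-2-pyrones there. The cap is needed because the free enol would protonate 8 in step 5.

Step 5
Reactants: 7 3-acetyl-6-[4-(benzyloxy)phenyl]-5-methoxy-4-(methoxymethoxy)-2H-pyran-2-one; 8 1,1-dimethoxyethene
Product: 11 1-[4'-(benzyloxy)-2,5-dimethoxy-3-(methoxymethoxy)[1,1'-biphenyl]-4-yl]ethan-1-one, via bridged lactone cycloadduct 9 (not isolated), via dimethoxycyclohexadiene 10 (not isolated)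
Conditions: 8 (excess), toluene, sealed tube, 110–140 °C
Reagents that add atoms: none
Why: Pyrone 7 carries the acetyl and the lactone carbonyl on the same carbon (C3), which lowers its acceptor orbital, so it reacts as the 4π acceptor with the electron-rich 2π donor 8 in an inverse-electron-demand Diels–Alder reaction; the closest known reaction type is the benzannulation of 3-alkoxycarbonyl- and 3-acyl-2-pyrones with 1,1-dimethoxyethene. Bond formation should be asynchronous or stepwise through a zwitterion: the nucleophilic CH2 of 8 attacks the aryl-bearing terminus C6 and the acetal carbon then bonds to the acetyl-bearing C3, giving bridged lactone 9. Ring B is therefore closed by an intermolecular (4+2) cycloaddition across the diene termini of the pyrone, not by an exo or endo cyclisation of a chain. Adduct 9 loses CO2 by retro-(4+2) cycloreversion to cyclohexadiene 10, and 10 loses one molecule of methanol across the new C4–C5 bond (thermally, or on a mild acid or base work-up) to give the arene with OMe at C4 and H at C5. The two bridgehead stereocentres of 9 are tied to each other by the bicycle, form as a racemate and vanish in the next events, so no stereocontrol is needed. The selectivity required is regiochemical, attack at C6 and C3 and not at the oxygen-bearing C4 that is β to both carbonyls; it is secured by the polarity match (donor carbon of 8 to the vinylogous acceptor terminus, oxocarbenium carbon to the enolate-like C3), by electron release from the 4-alkoxy oxygen that blunts C4, and by the fact that only the cycloaddition channel is made irreversible by gas evolution. Excess 8 also scavenges the liberated methanol.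

Step 6
Reactants: 11 1-[4'-(benzyloxy)-2,5-dimethoxy-3-(methoxymethoxy)[1,1'-biphenyl]-4-yl]ethan-1-one
Product: 12 1-[4'-(benzyloxy)-3-hydroxy-2,5-dimethoxy[1,1'-biphenyl]-4-yl]ethan-1-one
Conditions: HCl (cat.), MeOH, 40 °C
Reagents that add atoms: none
Why: Acid-catalysed acetal exchange (MOM cleavage) in methanol; the ether ortho to the acetyl group cleaves especially easily because the liberated phenol is hydrogen-bonded to the carbonyl, while benzyl and methyl aryl ethers are inert.

Step 7
Reactants: 12 1-[4'-(benzyloxy)-3-hydroxy-2,5-dimethoxy[1,1'-biphenyl]-4-yl]ethan-1-one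
Product: 13 4'-(benzyloxy)-4-(1-hydroxyethyl)-2,5-dimethoxy[1,1'-biphenyl]-3-ol (racemic)
Conditions: NaBH4, MeOH–THF, 0 °C to rt
Reagents that add atoms: none
Why: Borohydride reduction of an aryl methyl ketone; the phenoxide formed in situ slows but does not stop it. The new benzylic stereocentre forms as a racemate, which is immaterial because this carbon becomes the sp2 carbon C3.

Step 8
Reactants: 13 4'-(benzyloxy)-4-(1-hydroxyethyl)-2,5-dimethoxy[1,1'-biphenyl]-3-ol
Product: 14 {1-[4'-(benzyloxy)-3-hydroxy-2,5-dimethoxy[1,1'-biphenyl]-4-yl]ethyl}triphenylphosphonium bromide (racemic)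
Conditions: PPh3·HBr, MeCN, reflux
Reagents that add atoms: triphenylphosphine hydrobromide, Br.c1ccc(cc1)P(c1ccccc1)c1ccccc1
Why: Acid-mediated ionisation of the o-hydroxybenzylic alcohol to an o-quinone methide (a benzylic cation stabilised by the ortho oxygens) and capture by PPh3, the standard preparation of (2-hydroxybenzyl)phosphonium salts. The stereocentre stays racemic and is erased in step 9.

Step 9
Reactants: 14 {1-[4'-(benzyloxy)-3-hydroxy-2,5-dimethoxy[1,1'-biphenyl]-4-yl]ethyl}triphenylphosphonium bromide; 15 methyl malonyl chloride (methyl 3-chloro-3-oxopropanoate)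
Product: 18 methyl 2-{6-[4-(benzyloxy)phenyl]-4,7-dimethoxy-3-methyl-1-benzofuran-2-yl}acetate, via O-malonyl phosphonium salt 16 (not isolated), via acylated ylide 17 (not isolated)
Conditions: 15, Et3N, toluene, 0 °C to rt; then reflux
Reagents that add atoms: none
Why: Intramolecular Wittig reaction of an O-acylated (2-hydroxybenzyl)phosphonium ylide, an established benzofuran synthesis: the phenol is acylated by 15 to give 16, Et3N forms ylide 17, and the ylide carbon attacks the activated aryl ester carbonyl in a five-membered closure. Ph3P=O is expelled and the C2=C3 bond is set with CH2CO2Me at C2 and CH3 at C3; no stereocentre remains.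

Step 10
Reactants: 18 methyl 2-{6-[4-(benzyloxy)phenyl]-4,7-dimethoxy-3-methyl-1-benzofuran-2-yl}acetate
Product: 19 phenylcandilide B, methyl 2-[6-(4-hydroxyphenyl)-4,7-dimethoxy-3-methyl-1-benzofuran-2-yl]acetate
Conditions: H2 (1 atm), Pd/C, EtOAc–MeOH, rt
Reagents that add atoms: none
Why: Hydrogenolysis of the benzyl aryl ether over Pd/C; the tetrasubstituted aromatic furan double bond, the methyl ester and the aryl methyl ethers are untouched under these mild conditions.

## Compound list

1 | methyl 4-methoxyacetoacetate (methyl 4-methoxy-3-oxobutanoate) | COCC(=O)CC(=O)OC | starting material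
2 | methyl 4-(benzyloxy)benzoate | COC(=O)c1ccc(OCc2ccccc2)cc1 | starting material
3 | methyl 5-[4-(benzyloxy)phenyl]-4-methoxy-3,5-dioxopentanoate (C4 labile, racemic) | COC(=O)CC(=O)C(OC)C(=O)c1ccc(OCc2ccccc2)cc1 | intermediate
4 | 6-[4-(benzyloxy)phenyl]-4-hydroxy-5-methoxy-2H-pyran-2-one | COC1=C(c2ccc(OCc3ccccc3)cc2)OC(=O)C=C1O | intermediate
5 | 6-[4-(benzyloxy)phenyl]-5-methoxy-2-oxo-2H-pyran-4-yl acetate | CC(=O)OC1=CC(=O)OC(c2ccc(OCc3ccccc3)cc2)=C1OC | intermediate (not isolated)
6 | 3-acetyl-6-[4-(benzyloxy)phenyl]-4-hydroxy-5-methoxy-2H-pyran-2-one | CC(=O)C1=C(O)C(OC)=C(c2ccc(OCc3ccccc3)cc2)OC1=O | intermediate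
7 | 3-acetyl-6-[4-(benzyloxy)phenyl]-5-methoxy-4-(methoxymethoxy)-2H-pyran-2-one | CC(=O)C1=C(OCOC)C(OC)=C(c2ccc(OCc3ccccc3)cc2)OC1=O | intermediate
8 | 1,1-dimethoxyethene | C=C(OC)OC | starting material
9 | 4-acetyl-1-[4-(benzyloxy)phenyl]-6,8,8-trimethoxy-5-(methoxymethoxy)-2-oxabicyclo[2.2.2]oct-5-en-3-one (racemic, one enantiomer drawn; bridgeheads tied by the bicycle) | CC(=O)[C@@]12C(=O)O[C@@](c3ccc(OCc4ccccc4)cc3)(CC1(OC)OC)C(OC)=C2OCOC | intermediate (not isolated)
10 | 1-{4-[4-(benzyloxy)phenyl]-3,6,6-trimethoxy-2-(methoxymethoxy)cyclohexa-1,3-dien-1-yl}ethan-1-one | CC(=O)C1=C(OCOC)C(OC)=C(c2ccc(OCc3ccccc3)cc2)CC1(OC)OC | intermediate (not isolated)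
11 | 1-[4'-(benzyloxy)-2,5-dimethoxy-3-(methoxymethoxy)[1,1'-biphenyl]-4-yl]ethan-1-one | CC(=O)c1c(OCOC)c(OC)c(-c2ccc(OCc3ccccc3)cc2)cc1OC | intermediate
12 | 1-[4'-(benzyloxy)-3-hydroxy-2,5-dimethoxy[1,1'-biphenyl]-4-yl]ethan-1-one | CC(=O)c1c(O)c(OC)c(-c2ccc(OCc3ccccc3)cc2)cc1OC | intermediate
13 | 4'-(benzyloxy)-4-(1-hydroxyethyl)-2,5-dimethoxy[1,1'-biphenyl]-3-ol (racemic) | CC(O)c1c(O)c(OC)c(-c2ccc(OCc3ccccc3)cc2)cc1OC | intermediate
14 | {1-[4'-(benzyloxy)-3-hydroxy-2,5-dimethoxy[1,1'-biphenyl]-4-yl]ethyl}triphenylphosphonium bromide (racemic) | CC(c1c(O)c(OC)c(-c2ccc(OCc3ccccc3)cc2)cc1OC)[P+](c1ccccc1)(c1ccccc1)c1ccccc1.[Br-] | intermediate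
15 | methyl malonyl chloride (methyl 3-chloro-3-oxopropanoate) | COC(=O)CC(=O)Cl | starting material
16 | {1-[4'-(benzyloxy)-2,5-dimethoxy-3-(3-methoxy-3-oxopropanoyloxy)[1,1'-biphenyl]-4-yl]ethyl}triphenylphosphonium bromide (racemic) | COC(=O)CC(=O)Oc1c(OC)c(-c2ccc(OCc3ccccc3)cc2)cc(OC)c1C(C)[P+](c1ccccc1)(c1ccccc1)c1ccccc1.[Br-] | intermediate (not isolated)
17 | 4'-(benzyloxy)-2,5-dimethoxy-4-[1-(triphenyl-λ5-phosphanylidene)ethyl][1,1'-biphenyl]-3-yl methyl propanedioate | COC(=O)CC(=O)Oc1c(OC)c(-c2ccc(OCc3ccccc3)cc2)cc(OC)c1C(C)=P(c1ccccc1)(c1ccccc1)c1ccccc1 | intermediate (not isolated)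
18 | methyl 2-{6-[4-(benzyloxy)phenyl]-4,7-dimethoxy-3-methyl-1-benzofuran-2-yl}acetate | COC(=O)Cc1oc2c(OC)c(-c3ccc(OCc4ccccc4)cc3)cc(OC)c2c1C | intermediate
19 | phenylcandilide B, methyl 2-[6-(4-hydroxyphenyl)-4,7-dimethoxy-3-methyl-1-benzofuran-2-yl]acetate | COC(=O)Cc1oc2c(OC)c(-c3ccc(O)cc3)cc(OC)c2c1C | target

## Step count and least certain steps

Total step count: 10. Longest linear sequence: 10 steps (from 1 or 2 to 19).

**Step 5 (key step).** The most likely failure is a cycloaddition slowed by electron release from the two ring oxygens and the alkoxyphenyl group. At the temperature then needed, the ketene acetal may be consumed by oligomerisation, or it may attack C4 and displace the methoxymethoxy group by addition–elimination. Incomplete loss of methanol from 10 is a lesser concern that a mild acid or base treatment should cure. The fallback sets out from 7 and changes the two-carbon partner from an alkene to an alkyne, methoxyethyne (prepared from chloroacetaldehyde dimethyl acetal and NaNH2). Its linear donor is less hindered at the congested C3 terminus, and it has no β-hydrogen through which to fragment to a ketene on heating. Cycloaddition would give the bridged diene lactone F1, which becomes aromatic simply by losing CO2, so no elimination is needed and the route is rejoined at 11. This changes the class of 2π partner and the way aromaticity is reached, not only the temperature.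

**Step 9.** The most likely failures are proton transfer from the acidic malonate methylene of 16 to the ylide (or ketene formation from 15), C-acylation of the ylide, or reversion of the hindered secondary phosphonium phenoxide to an o-quinone methide with loss of PPh3. Each diverts material before the olefination. The fallback sets out from phenol ketone 12, bypassing steps 7–9, and rejoins at 18:
- O-alkylation with methyl bromoacetate and K2CO3 in DMF gives the aryloxyacetate F2.
- NaOMe in MeOH closes ring A by intramolecular aldol condensation onto the acetyl group, giving the benzofuran-2-carboxylate F3.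
- LiOH gives the carboxylic acid F4, and oxalyl chloride gives the acid chloride F5.
- Diazomethane gives the diazoketone F6.
- Wolff rearrangement with silver benzoate (PhCO2Ag) and Et3N in MeOH completes the Arndt–Eistert homologation to 18.

**Step 4.** The most likely failure is alkylation of the ambident tricarbonyl anion of 6 at the acetyl oxygen or the lactone carbonyl oxygen instead of O4, or hydrolytic loss of the vinylogous acetal during isolation. The fallback sets out from 4 with the order of events reversed and rejoins at 7:
- Compound 4 is protected first (MOMCl, iPr2NEt), since simple 4-hydroxy-2-pyrones alkylate cleanly at O4, giving the methoxymethyl ether F7.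
- NBS brominates the only free ring carbon, C3, giving the bromopyrone F8.
- Stille coupling with tributyl(1-ethoxyvinyl)stannane and Pd(PPh3)4 gives the enol ether F9.
- Brief treatment with dilute aqueous acid at 0 °C unmasks the acetyl group and returns 7.

**Step 1.** The most likely failure is incomplete acylation: the triketo ester product quenches the dianion, and a benzoate deactivated by a para alkoxy group is a sluggish acylating agent, so self-condensation of 1 competes. The fallback sets out from 1 and rejoins at 3 through the aldol oxidation level. The dianion of 1 adds to 4-(benzyloxy)benzaldehyde to give the δ-hydroxy-β-keto ester F10 as a mixture of diastereomers. Dess–Martin oxidation of F10 then gives 3.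

## Further compounds

F1 | step 5 | 4-acetyl-1-[4-(benzyloxy)phenyl]-6,8-dimethoxy-5-(methoxymethoxy)-2-oxabicyclo[2.2.2]octa-5,7-dien-3-one (racemic, not isolated) | CC(=O)[C@@]12C(=O)O[C@@](c3ccc(OCc4ccccc4)cc3)(C=C1OC)C(OC)=C2OCOC
F2 | step 9 | methyl 2-{[4-acetyl-4'-(benzyloxy)-2,5-dimethoxy[1,1'-biphenyl]-3-yl]oxy}acetate | COC(=O)COc1c(OC)c(-c2ccc(OCc3ccccc3)cc2)cc(OC)c1C(C)=O
F3 | step 9 | methyl 6-[4-(benzyloxy)phenyl]-4,7-dimethoxy-3-methyl-1-benzofuran-2-carboxylate | COC(=O)c1oc2c(OC)c(-c3ccc(OCc4ccccc4)cc3)cc(OC)c2c1C
F4 | step 9 | 6-[4-(benzyloxy)phenyl]-4,7-dimethoxy-3-methyl-1-benzofuran-2-carboxylic acid | OC(=O)c1oc2c(OC)c(-c3ccc(OCc4ccccc4)cc3)cc(OC)c2c1C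
F5 | step 9 | 6-[4-(benzyloxy)phenyl]-4,7-dimethoxy-3-methyl-1-benzofuran-2-carbonyl chloride | ClC(=O)c1oc2c(OC)c(-c3ccc(OCc4ccccc4)cc3)cc(OC)c2c1C
F6 | step 9 | 1-{6-[4-(benzyloxy)phenyl]-4,7-dimethoxy-3-methyl-1-benzofuran-2-yl}-2-diazoethan-1-one | [N-]=[N+]=CC(=O)c1oc2c(OC)c(-c3ccc(OCc4ccccc4)cc3)cc(OC)c2c1C
F7 | step 4 | 6-[4-(benzyloxy)phenyl]-5-methoxy-4-(methoxymethoxy)-2H-pyran-2-one | COCOC1=CC(=O)OC(c2ccc(OCc3ccccc3)cc2)=C1OC
F8 | step 4 | 6-[4-(benzyloxy)phenyl]-3-bromo-5-methoxy-4-(methoxymethoxy)-2H-pyran-2-one | COCOC1=C(Br)C(=O)OC(c2ccc(OCc3ccccc3)cc2)=C1OC
F9 | step 4 | 6-[4-(benzyloxy)phenyl]-3-(1-ethoxyethenyl)-5-methoxy-4-(methoxymethoxy)-2H-pyran-2-one | CCOC(=C)C1=C(OCOC)C(OC)=C(c2ccc(OCc3ccccc3)cc2)OC1=O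
F10 | step 1 | methyl 5-[4-(benzyloxy)phenyl]-5-hydroxy-4-methoxy-3-oxopentanoate (mixture of racemic diastereomers) | COC(=O)CC(=O)C(OC)C(O)c1ccc(OCc2ccccc2)cc1
A1 | alternative 1 | 6-[4-(benzyloxy)phenyl]-4-methoxy-3-methyl-1-benzofuran-7-ol | Cc1coc2c(O)c(-c3ccc(OCc4ccccc4)cc3)cc(OC)c12
A2 | alternative 1 | pentacarbonyl[methoxy(4-methylfuran-3-yl)methylidene]chromium | COC(=[Cr](=C=O)(=C=O)(=C=O)(=C=O)=C=O)c1cocc1C
A3 | alternative 1 | 1-(benzyloxy)-4-ethynylbenzene | C#Cc1ccc(OCc2ccccc2)cc1
A4 | alternative 2 | methyl 2-{6-[4-(benzyloxy)phenyl]-4,7-dimethoxy-3-methyl-2,3-dihydro-1-benzofuran-2-yl}acetate (trans, racemic, one enantiomer drawn) | COC(=O)C[C@@H]1Oc2c(OC)c(-c3ccc(OCc4ccccc4)cc3)cc(OC)c2[C@H]1C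
A5 | alternative 2 | 4'-(benzyloxy)-4-(but-3-en-2-yl)-2,5-dimethoxy[1,1'-biphenyl]-3-ol (racemic) | C=CC(C)c1c(O)c(OC)c(-c2ccc(OCc3ccccc3)cc2)cc1OC
A6 | alternative 3 | tert-butyl 6-[4-(benzyloxy)phenyl]-4,7-dihydroxy-2-(2-methoxy-2-oxoethyl)-3-methyl-1-benzofuran-5-carboxylate | COC(=O)Cc1oc2c(O)c(-c3ccc(OCc4ccccc4)cc3)c(C(=O)OC(C)(C)C)c(O)c2c1C
A7 | alternative 3 | methyl 2-[3-methyl-4-oxo-6-(phenylsulfonyl)-4H,6H-furo[3,4-b]furan-2-yl]acetate (racemic) | COC(=O)Cc1oc2c(c1C)C(=O)OC2S(=O)(=O)c1ccccc1
A8 | alternative 3 | tert-butyl (E)-3-[4-(benzyloxy)phenyl]prop-2-enoate | CC(C)(C)OC(=O)/C=C/c1ccc(OCc2ccccc2)cc1
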